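## Structural features

The target is a 4-aryl-3,4-dihydrocoumarin: ring A, a benzene ring with five substituents, is fused through C4a and C8a to ring B, a six-membered aryl lactone (O1–C2–C3–C4–C4a–C8a). Ring A carries a methyl group at C5, a free hydroxyl at C7 and, between them at C6, ring D, a 4-methoxy-2-pyranone joined through its own C6. The pyranone side of that axis offers only a ring oxygen and a CH, so rotation should be free and no atropisomers are expected. Ring C, a 4-hydroxyphenyl group, sits on C4, the only stereocentre (R); it is doubly benzylic, β to the lactone carbonyl, has no stereogenic neighbour and cannot be epimerised by enolisation. The fragile parts are the aryl ester of ring B (opened by hydroxide, alkoxide, amines or basic fluoride), the vinylogous methyl carbonate of ring D, and the two phenols once they are free. The real difficulty is the C4–C4a bond, which must be made enantioselectively at a ring carbon wedged between the C5 methyl and the C8a oxygen, and in preference to C8, the other carbon ortho to that oxygen. The key step uses the fact that C2–C3–C4 with ring C is a p-coumaroyl unit (electrophilic at C4 and C2), while the C8a oxygen and C4a form a phenol with an enol-like ortho carbon para to O7, so ring B and C4 can arise in one operation.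

## Logic of the disconnections

18 to 17. The two phenolic O–H bonds are traced back to O–Si bonds at O7 and at the ring C oxygen. Both phenols must be masked during carbene catalysis, and identical masks fall in one operation. Nothing is gained in skeleton, but the end game shrinks to one step. The demand is a fluoride source acidic enough that no phenoxide is free to open ring B.

17 to 11 and 16. C4–C4a and O1–C2 are cut. This retraces the presumed biosynthetic union, removes ring B and the only stereocentre together, and leaves two achiral fragments of similar size. The forward step must bond C4a and not C8, must prefer C–C bond formation over simple O-acylation, and must distinguish the two faces of the acyl azolium.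

11 to 10. The O–benzyl bond on the C8a oxygen is cut. The two ring A oxygens have to be told apart, and the one that will become the lactone oxygen needs a mask that leaves under neutral conditions while the O7 silyl ether stays. The demand is hydrogenolysis that spares the pyranone.

10 to 9. The O–CH3 bond of ring D is cut, leaving a vinylogous acid. The demand is methylation at the C4 oxygen and not at the ring carbonyl oxygen or at carbon; it is done here, before the base-sensitive ring B exists.

9 to 7 (through 8). Pyranone O1–C2 is cut. Ring D opens to a ketone whose enol oxygen can trap an acylketene stored as a dioxinone, so the closure needs only heat and no base. The demand is dilution, so that 8 cyclises and does not dimerise.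

7 to 6, and 6 to 3 and 4 (through 5). The oxidation level of the benzylic carbon is lowered, then pyranone C5–C6 is cut. The acyl carbon on ring A sits between a methyl and a silyloxy group; a formyl group there accepts a carbon nucleophile readily, whereas an ester would not and its ortho-methyl is laterally acidic. The price is one oxidation step. The demand is a cold quench of the aldolate, so that the silyl group does not move from the phenol oxygen to the alkoxide.

3 to 2 to 1. The O–Si bond and then the O–benzyl bond are cut. The order is dictated by the hydrogen bond of the ortho hydroxyl to the formyl group: the para hydroxyl is alkylated first with a weak base, and the hindered ortho one is then silylated with a silyl triflate.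

16 to 15 to 13 and 14, and 13 to 12. The aldehyde oxidation level is lowered, the C(sp2)–C(sp) bond is cut, and the O–Si bond is cut. Each forward step is routine; the only demand is that 16, an electrophilic ynal, is used fresh.

## Other disconnections considered

Alternative 1: The cut falls on ring A, at C5–CH3 and at the C6–C(sp) bond that later becomes the ring A–pyranone bond. The bromide A2 (ring B and C4 in place, C5 still C–H) and the enynoate A3 would be merged into A1.
- Forward step: zerovalent palladium inserts into C6–Br, a transient strained bicyclic alkene relays the metal to C5–H, a methyl sulfonate alkylates the palladacycle, the mediator is extruded, and the aryl palladium is intercepted by the terminal alkyne of A3.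
- In favour: the methoxy group of ring D arrives inside A3 with its position fixed, so the ambident methylation of step 6 disappears; on this point the alternative is the better one. C4 would also be set upstream on a ring without the C5 methyl, a less crowded carbon than in step 11, which is a second advantage.
- Against: the C5–H bond is buttressed by the diarylmethine on C4a, where such relays are most sensitive to crowding. An electron-rich aryl bromide is a reluctant partner. The hot carbonate base would threaten the aryl lactone of ring B. Direct alkynylation at C6 without methylation is a likely competing path.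
- Comparison: A1 still lacks ring D (a 6-endo closure onto the alkyne) and carries two benzyl ethers, so two steps follow and the enantioselective step is only moved upstream. Three components must react in order at one metal, against two in the carbene annulation. The key step builds two bonds but no ring and no stereocentre, whereas step 11 builds two bonds, ring B and C4; the total count would be at best equal.

Alternative 2: Ring A is dismantled across C4a–C5 and C6–C7. The diene A5, whose stereocentre would stem from desymmetrisation of a prochiral glutarate, would add to the ynoate A6 and lose methanol to give the benzoate A4.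
- In favour: the polarity match of the nucleophilic diene terminus with the β-carbon of A6 places every substituent of ring A unambiguously, so the C4a/C8 question of step 11 does not arise; here the alternative is the better one. The stereocentre comes from a well-understood desymmetrisation and not from a crowded catalytic C–C bond formation, which is at least equal in stereochemical security.
- Against: the diene terminus that must bond to the methyl-bearing alkyne carbon carries a branched substituent, and A6 is a weak dienophile. The heating this requires invites silyl and hydrogen shifts in A5. The C6 ester of A4, flanked by methyl and hydroxyl, must still become the pyranone, which is the hindered-acyl problem the chosen route avoids with an aldehyde.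
- Comparison: a thermal cycloaddition and aromatisation is mechanistically simpler than carbene catalysis. But A4 is far from 18: the side chain must be raised to the acid level and lactonised, the phenols differentiated, and ring D built and methylated. That is roughly as many steps after A4 as the chosen route needs in total, on top of a long linear preparation of A5.

Alternative 3: Ring D is cut at pyranone C5–C6 and O1–C2. The acid chloride A8 would acylate the terminal carbon of the dienol ether A9, and the enol oxygen of the resulting aryl diketoester would close on the ester to give the hydroxypyranone A7.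
- In favour: an acid chloride is reactive enough to overcome the two ortho substituents, and the acylation and ring closure are of a well-known type. The pyranone is made last and never meets the carbene or hydrogen; in this respect the alternative is equal or slightly better. The key step forms two bonds and one ring, equal to step 11 on those counts.
- Against: A8 holds a second acyl donor, the aryl lactone of ring B, which competes for the nucleophile. The C6 carboxyl must be carried through the asymmetric construction of ring B, where it makes the phenol a poorer nucleophile, and then be unmasked beside that lactone. The O-methylation after A7 needs base with ring B present; the chosen plan does all basic chemistry before ring B exists.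
- Comparison: two steps follow A7 (methylation, debenzylation) against one after 17, and the key step sets no stereocentre, so C4 needs a separate enantioselective step upstream.

Key step: step 11

Remark: the antipode of the aminoindanol triazolium salt that gives (4R) is taken to be (5aR,10bS) by analogy with naphthol annulations; both antipodes are commercial, and the other is used unchanged if the analogy proves inverted.

Remark: the ring A acyl carbon is brought in as an aldehyde (one step more than an ester acylation), because an ester flanked by methyl and silyloxy groups is not a defensible acceptor for a dienolate.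

## Route

Step 1
Reactants: 1 2,4-dihydroxy-6-methylbenzaldehyde
Product: 2 4-(benzyloxy)-2-hydroxy-6-methylbenzaldehyde
Conditions: BnBr (1.05 equiv), NaHCO3, KI (cat.), MeCN, 80 °C
Reagents that add atoms: benzyl bromide, BrCc1ccccc1
Why: Williamson etherification; the C2 hydroxyl is held in a hydrogen bond to the formyl oxygen and is the weaker acid, so bicarbonate and one equivalent of halide should alkylate only the para hydroxyl.

Step 2
Reactants: 2 4-(benzyloxy)-2-hydroxy-6-methylbenzaldehyde
Product: 3 4-(benzyloxy)-2-methyl-6-(triisopropylsilyloxy)benzaldehyde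
Conditions: TIPSOTf, 2,6-lutidine, CH2Cl2, 0 °C to rt
Reagents that add atoms: triisopropylsilyl trifluoromethanesulfonate, CC(C)[Si](OS(=O)(=O)C(F)(F)F)(C(C)C)C(C)C
Why: O-silylation with a silyl triflate overcomes the hydrogen-bonded, flanked phenol; the bulky silyl ether should survive enolate, oxidation and hydrogenolysis conditions and later shields C8.

Step 3
Reactants: 3 4-(benzyloxy)-2-methyl-6-(triisopropylsilyloxy)benzaldehyde; 4 2,2,6-trimethyl-4H-1,3-dioxin-4-one
Product: 6 aldol adduct 6-{2-[4-(benzyloxy)-2-methyl-6-(triisopropylsilyloxy)phenyl]-2-hydroxyethyl}-2,2-dimethyl-4H-1,3-dioxin-4-one (racemic), via lithium dienolate 5 (not isolated)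
Conditions: LDA, THF, −78 °C; then 3, −78 °C; AcOH quench at −78 °C
Reagents that add atoms: none
Why: Vinylogous aldol addition; the dienolate reacts at its exocyclic carbon with the non-enolisable aldehyde, which is attacked readily even between two ortho substituents. Quenching cold forestalls transfer of the silyl group to the new alkoxide; the carbinol centre is racemic and is destroyed in step 4.

Step 4
Reactants: 6 aldol adduct (racemic)
Product: 7 6-{2-[4-(benzyloxy)-2-methyl-6-(triisopropylsilyloxy)phenyl]-2-oxoethyl}-2,2-dimethyl-4H-1,3-dioxin-4-one
Conditions: Dess–Martin periodinane, CH2Cl2, 0 °C to rt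
Reagents that add atoms: none
Why: Dess–Martin oxidation of a secondary benzylic alcohol to the ketone under near-neutral conditions that should leave the dioxinone, the benzyl ether and the aryl silyl ether untouched.

Step 5
Reactants: 7 6-{2-[4-(benzyloxy)-2-methyl-6-(triisopropylsilyloxy)phenyl]-2-oxoethyl}-2,2-dimethyl-4H-1,3-dioxin-4-one
Product: 9 6-[4-(benzyloxy)-2-methyl-6-(triisopropylsilyloxy)phenyl]-4-hydroxy-2H-pyran-2-one, via acylketene 8 (not isolated)
Conditions: toluene (0.02 M), 110 °C
Reagents that add atoms: none
Why: Thermal retro-[4+2] of the dioxinone expels acetone; the acylketene is trapped by the enol oxygen of the aryl ketone (six-membered lactonisation at the ketene carbon) and tautomerises to the 4-hydroxy-2-pyranone. Dilution suppresses ketene dimerisation.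

Step 6
Reactants: 9 6-[4-(benzyloxy)-2-methyl-6-(triisopropylsilyloxy)phenyl]-4-hydroxy-2H-pyran-2-one
Product: 10 6-[4-(benzyloxy)-2-methyl-6-(triisopropylsilyloxy)phenyl]-4-methoxy-2H-pyran-2-one
Conditions: Me2SO4, K2CO3, acetone, rt to 50 °C
Reagents that add atoms: dimethyl sulfate, COS(=O)(=O)OC
Why: O-alkylation of the vinylogous acid; dimethyl sulfate with carbonate in acetone is the standard way to 4-methoxy-2-pyranones and should favour the C4 oxygen over the ring carbonyl oxygen. Carbonate in an aprotic solvent should not cleave the aryl silyl ether.

Step 7
Reactants: 10 6-[4-(benzyloxy)-2-methyl-6-(triisopropylsilyloxy)phenyl]-4-methoxy-2H-pyran-2-one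
Product: 11 6-[4-hydroxy-6-methyl-2-(triisopropylsilyloxy)phenyl]-4-methoxy-2H-pyran-2-one
Conditions: H2 (1 atm), 10% Pd/C, EtOAc, rt
Reagents that add atoms: none
Why: Hydrogenolysis of a benzyl aryl ether; the push-pull 4-methoxy-2-pyranone ring and the silyl ether should not be reduced at one atmosphere and room temperature in a non-protic solvent.

Step 8
Reactants: 12 4-iodophenol
Product: 13 (4-iodophenoxy)triisopropylsilane
Conditions: TIPSCl, imidazole, DMF, rt
Reagents that add atoms: triisopropylsilyl chloride, CC(C)[Si](Cl)(C(C)C)C(C)C
Why: Routine silylation of an unhindered phenol; the group matches the O7 ether so that both fall together in step 12.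

Step 9
Reactants: 13 (4-iodophenoxy)triisopropylsilane; 14 propargyl alcohol
Product: 15 3-[4-(triisopropylsilyloxy)phenyl]prop-2-yn-1-ol
Conditions: PdCl2(PPh3)2 (2 mol %), CuI (4 mol %), Et3N, THF, rt
Reagents that add atoms: none
Why: Sonogashira coupling of an aryl iodide with a terminal alkyne at room temperature; the aryl silyl ether is stable to triethylamine.

Step 10
Reactants: 15 3-[4-(triisopropylsilyloxy)phenyl]prop-2-yn-1-ol
Product: 16 3-[4-(triisopropylsilyloxy)phenyl]prop-2-ynal
Conditions: Dess–Martin periodinane, CH2Cl2, 0 °C to rt
Reagents that add atoms: none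
Why: Dess–Martin oxidation of a propargylic alcohol stops cleanly at the ynal; 16 is used soon after preparation.

Step 11
Reactants: 11 6-[4-hydroxy-6-methyl-2-(triisopropylsilyloxy)phenyl]-4-methoxy-2H-pyran-2-one; 16 3-[4-(triisopropylsilyloxy)phenyl]prop-2-ynal
Product: 17 (4R)-6-(4-methoxy-2-oxo-2H-pyran-6-yl)-5-methyl-7-(triisopropylsilyloxy)-4-[4-(triisopropylsilyloxy)phenyl]chroman-2-one
Conditions: (5aR,10bS)-2-mesityl-5a,10b-dihydro-4H,6H-indeno[2,1-b][1,2,4]triazolo[4,3-d][1,4]oxazin-2-ium chloride (10 mol %), i-Pr2NEt (10 mol %), 4 Å MS, toluene, 40 °C, 16 (1.3 equiv) added slowly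
Reagents that add atoms: none
Why: The carbene adds to the formyl group of 16 and internal redox through the allenol gives the (E)-α,β-unsaturated acyl azolium without an external oxidant. The phenoxide of 11 then joins C4a to the β-carbon, by direct conjugate addition or by addition at the acyl carbon followed by a [3,3] shift, and tautomerisation restores ring A. Ring B closes by 6-exo-trig lactonisation of the C8a oxygen onto the acyl azolium carbonyl, which releases the carbene. The closest known type is the carbene-catalysed enantioselective annulation of ynal-derived acyl azoliums with naphthols and other stable enols to 4-aryl dihydrocoumarins; an electron-rich resorcinol monoether belongs to the same class. C4 is set in the C–C bond-forming event: the indane wall of the aminoindanol triazolylidene covers one face of the planar acyl azolium, so the arene should add to the open face, and the centre cannot epimerise afterwards. Regioselectivity is needed between C4a and C8, both ortho to the free hydroxyl; only C4a is para to O7, and the silyl group on O7, turned away from the pyranone, covers C8. O-acylation to an aryl cinnamate should be reversible under carbene catalysis, the other two phenols are silylated, and slow addition of 16 limits ynal oligomerisation.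

Step 12
Reactants: 17 (4R)-6-(4-methoxy-2-oxo-2H-pyran-6-yl)-5-methyl-7-(triisopropylsilyloxy)-4-[4-(triisopropylsilyloxy)phenyl]chroman-2-one
Product: 18 (4R)-7-hydroxy-4-(4-hydroxyphenyl)-6-(4-methoxy-2-oxo-2H-pyran-6-yl)-5-methylchroman-2-one (target)
Conditions: HF·pyridine, pyridine, THF, 0 °C to rt
Reagents that add atoms: none
Why: Fluoride-driven cleavage of both aryl O–Si bonds in an acidic medium; no phenoxide is free, so the aryl lactone of ring B and the pyranone should stay closed, and C4 keeps its configuration.

## Compound list

1 | 2,4-dihydroxy-6-methylbenzaldehyde | O=Cc1c(C)cc(O)cc1O | starting material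
2 | 4-(benzyloxy)-2-hydroxy-6-methylbenzaldehyde | O=Cc1c(C)cc(OCc2ccccc2)cc1O | intermediate
3 | 4-(benzyloxy)-2-methyl-6-(triisopropylsilyloxy)benzaldehyde | O=Cc1c(C)cc(OCc2ccccc2)cc1O[Si](C(C)C)(C(C)C)C(C)C | intermediate
4 | 2,2,6-trimethyl-4H-1,3-dioxin-4-one | CC1=CC(=O)OC(C)(C)O1 | starting material
5 | lithium 2,2-dimethyl-6-methylidene-6H-1,3-dioxin-4-olate | [Li+].[O-]C1=CC(=C)OC(C)(C)O1 | intermediate (not isolated)
6 | 6-{2-[4-(benzyloxy)-2-methyl-6-(triisopropylsilyloxy)phenyl]-2-hydroxyethyl}-2,2-dimethyl-4H-1,3-dioxin-4-one (racemic) | CC1(C)OC(=O)C=C(CC(O)c2c(C)cc(OCc3ccccc3)cc2O[Si](C(C)C)(C(C)C)C(C)C)O1 | intermediate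
7 | 6-{2-[4-(benzyloxy)-2-methyl-6-(triisopropylsilyloxy)phenyl]-2-oxoethyl}-2,2-dimethyl-4H-1,3-dioxin-4-one | CC1(C)OC(=O)C=C(CC(=O)c2c(C)cc(OCc3ccccc3)cc2O[Si](C(C)C)(C(C)C)C(C)C)O1 | intermediate
8 | 5-[4-(benzyloxy)-2-methyl-6-(triisopropylsilyloxy)phenyl]-3,5-dioxopent-1-en-1-one (acylketene) | O=C=CC(=O)CC(=O)c1c(C)cc(OCc2ccccc2)cc1O[Si](C(C)C)(C(C)C)C(C)C | intermediate (not isolated)
9 | 6-[4-(benzyloxy)-2-methyl-6-(triisopropylsilyloxy)phenyl]-4-hydroxy-2H-pyran-2-one | O=c1cc(O)cc(-c2c(C)cc(OCc3ccccc3)cc2O[Si](C(C)C)(C(C)C)C(C)C)o1 | intermediate
10 | 6-[4-(benzyloxy)-2-methyl-6-(triisopropylsilyloxy)phenyl]-4-methoxy-2H-pyran-2-one | COc1cc(-c2c(C)cc(OCc3ccccc3)cc2O[Si](C(C)C)(C(C)C)C(C)C)oc(=O)c1 | intermediate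
11 | 6-[4-hydroxy-6-methyl-2-(triisopropylsilyloxy)phenyl]-4-methoxy-2H-pyran-2-one | COc1cc(-c2c(O[Si](C(C)C)(C(C)C)C(C)C)cc(O)cc2C)oc(=O)c1 | intermediate
12 | 4-iodophenol | Oc1ccc(I)cc1 | starting material
13 | (4-iodophenoxy)triisopropylsilane | CC(C)[Si](Oc1ccc(I)cc1)(C(C)C)C(C)C | intermediate
14 | propargyl alcohol | OCC#C | starting material
15 | 3-[4-(triisopropylsilyloxy)phenyl]prop-2-yn-1-ol | OCC#Cc1ccc(O[Si](C(C)C)(C(C)C)C(C)C)cc1 | intermediate
16 | 3-[4-(triisopropylsilyloxy)phenyl]prop-2-ynal | O=CC#Cc1ccc(O[Si](C(C)C)(C(C)C)C(C)C)cc1 | intermediate
17 | (4R)-6-(4-methoxy-2-oxo-2H-pyran-6-yl)-5-methyl-7-(triisopropylsilyloxy)-4-[4-(triisopropylsilyloxy)phenyl]chroman-2-one | COc1cc(-c2c(O[Si](C(C)C)(C(C)C)C(C)C)cc3c(c2C)[C@@H](c2ccc(O[Si](C(C)C)(C(C)C)C(C)C)cc2)CC(=O)O3)oc(=O)c1 | intermediate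
18 | (4R)-7-hydroxy-4-(4-hydroxyphenyl)-6-(4-methoxy-2-oxo-2H-pyran-6-yl)-5-methylchroman-2-one | COc1cc(-c2c(O)cc3c(c2C)[C@@H](c2ccc(O)cc2)CC(=O)O3)oc(=O)c1 | target

## Step count and least certain steps

Total: 12 steps. Longest linear sequence: 9 steps (steps 1 to 7, then 11 and 12); the ynal branch is steps 8 to 10.

**Step 11 (key step).** The phenoxide of 11 is conjugated to the pyranone and is a weaker carbon nucleophile than a naphthol, so the reaction may stall at reversible O-acylation or bond at C8. The C5 methyl may also erode facial discrimination, and the base may oligomerise the ynal. The fallback leaves carbene catalysis and sets C4 by rhodium-catalysed conjugate addition. It sets out from 11 and returns at 18.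
- Magnesium-mediated ortho-formylation of 11 (MgCl2, Et3N, paraformaldehyde, MeCN, reflux) should give 2-hydroxy-5-(4-methoxy-2-oxo-2H-pyran-6-yl)-6-methyl-4-(triisopropylsilyloxy)benzaldehyde F1.
- Wittig olefination with methyl (triphenylphosphoranylidene)acetate in hot N,N-diethylaniline, with thermal isomerisation and lactonisation, should give the coumarin 6-(4-methoxy-2-oxo-2H-pyran-6-yl)-5-methyl-7-(triisopropylsilyloxy)-2H-chromen-2-one F2.
- Asymmetric 1,4-addition of commercial 4-(tert-butyldimethylsilyloxy)phenylboronic acid with Rh(acac)(C2H4)2 and (R)-Segphos in dioxane–water at 60 °C should give (4R)-4-[4-(tert-butyldimethylsilyloxy)phenyl]-6-(4-methoxy-2-oxo-2H-pyran-6-yl)-5-methyl-7-(triisopropylsilyloxy)chroman-2-one F3. The ligand antipode is assigned by analogy with simple coumarins.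
- F3 is desilylated under the conditions of step 12 to 18.
- The formylation shares the C4a/C8 question with step 11, so this fallback answers reactivity and facial selectivity, not regiochemistry.

**Step 3.** Addition to the doubly ortho-substituted, electron-rich formyl group may be slow at −78 °C. On warming, the lithium alkoxide may take the silyl group from the neighbouring phenol oxygen, followed by elimination. The fallback uses a neutral nucleophile under Lewis acid activation, so no alkoxide is formed. It sets out from 3 and returns at 9.
- Mukaiyama aldol addition of the bis(trimethylsilyl) dienol ether of methyl acetoacetate (the reagent labelled A9) with BF3·OEt2 in CH2Cl2 at −78 °C should give methyl 5-[4-(benzyloxy)-2-methyl-6-(triisopropylsilyloxy)phenyl]-5-hydroxy-3-oxopentanoate F4.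
- Dess–Martin oxidation should give methyl 5-[4-(benzyloxy)-2-methyl-6-(triisopropylsilyloxy)phenyl]-3,5-dioxopentanoate F5.
- DBU in toluene should close F5 to 9 with loss of methanol.

**Step 12.** Acidic fluoride may cleave the hindered O7 silyl ether only slowly, and forcing the reaction with more basic fluoride may open ring B. The fallback accepts the opening and closes the ring again. It sets out from 17 and returns at 18.
- TBAF in wet THF removes both silyl groups and is allowed to hydrolyse the lactone, giving (3R)-3-[2,4-dihydroxy-5-(4-methoxy-2-oxo-2H-pyran-6-yl)-6-methylphenyl]-3-(4-hydroxyphenyl)propanoic acid F6.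
- Catalytic TsOH in warm toluene should relactonise F6 to 18. Only the C8a oxygen is ortho to the side chain, and C4 is untouched throughout.

**Step 6.** The ambident pyranone anion may be methylated partly at the ring carbonyl oxygen (giving the 2-methoxy-4-pyranone isomer) or at C3. The fallback reverses the polarity, so that the O–CH3 bond is brought in as methoxide. It sets out from 9 and returns at 10.
- TsCl and Et3N in CH2Cl2 should sulfonylate the C4 oxygen to 6-[4-(benzyloxy)-2-methyl-6-(triisopropylsilyloxy)phenyl]-2-oxo-2H-pyran-4-yl 4-methylbenzenesulfonate F7.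
- One equivalent of NaOMe in MeOH–THF at −20 °C should displace the sulfonate by addition–elimination at C4 to give 10. The low temperature and single equivalent protect the hindered aryl silyl ether.

## Further compounds

F1 | step 11 | 2-hydroxy-5-(4-methoxy-2-oxo-2H-pyran-6-yl)-6-methyl-4-(triisopropylsilyloxy)benzaldehyde | COc1cc(-c2c(O[Si](C(C)C)(C(C)C)C(C)C)cc(O)c(C=O)c2C)oc(=O)c1
F2 | step 11 | 6-(4-methoxy-2-oxo-2H-pyran-6-yl)-5-methyl-7-(triisopropylsilyloxy)-2H-chromen-2-one | COc1cc(-c2c(O[Si](C(C)C)(C(C)C)C(C)C)cc3oc(=O)ccc3c2C)oc(=O)c1
F3 | step 11 | (4R)-4-[4-(tert-butyldimethylsilyloxy)phenyl]-6-(4-methoxy-2-oxo-2H-pyran-6-yl)-5-methyl-7-(triisopropylsilyloxy)chroman-2-one | COc1cc(-c2c(O[Si](C(C)C)(C(C)C)C(C)C)cc3c(c2C)[C@@H](c2ccc(O[Si](C)(C)C(C)(C)C)cc2)CC(=O)O3)oc(=O)c1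
F4 | step 3 | methyl 5-[4-(benzyloxy)-2-methyl-6-(triisopropylsilyloxy)phenyl]-5-hydroxy-3-oxopentanoate (racemic) | COC(=O)CC(=O)CC(O)c1c(C)cc(OCc2ccccc2)cc1O[Si](C(C)C)(C(C)C)C(C)C
F5 | step 3 | methyl 5-[4-(benzyloxy)-2-methyl-6-(triisopropylsilyloxy)phenyl]-3,5-dioxopentanoate | COC(=O)CC(=O)CC(=O)c1c(C)cc(OCc2ccccc2)cc1O[Si](C(C)C)(C(C)C)C(C)C
F6 | step 12 | (3R)-3-[2,4-dihydroxy-5-(4-methoxy-2-oxo-2H-pyran-6-yl)-6-methylphenyl]-3-(4-hydroxyphenyl)propanoic acid | COc1cc(-c2c(O)cc(O)c(c2C)[C@@H](c2ccc(O)cc2)CC(=O)O)oc(=O)c1
F7 | step 6 | 6-[4-(benzyloxy)-2-methyl-6-(triisopropylsilyloxy)phenyl]-2-oxo-2H-pyran-4-yl 4-methylbenzenesulfonate | Cc1ccc(cc1)S(=O)(=O)Oc1cc(-c2c(C)cc(OCc3ccccc3)cc2O[Si](C(C)C)(C(C)C)C(C)C)oc(=O)c1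
A1 | alternative 1 | tert-butyl (E)-5-[(4R)-7-benzyloxy-4-(4-benzyloxyphenyl)-5-methyl-2-oxochroman-6-yl]-3-methoxypent-2-en-4-ynoate | CC(C)(C)OC(=O)/C=C(OC)\C#Cc1c(OCc2ccccc2)cc2c(c1C)[C@@H](c1ccc(OCc3ccccc3)cc1)CC(=O)O2
A2 | alternative 1 | (4R)-7-benzyloxy-4-(4-benzyloxyphenyl)-6-bromochroman-2-one | Brc1c(OCc2ccccc2)cc2c(c1)[C@@H](c1ccc(OCc3ccccc3)cc1)CC(=O)O2
A3 | alternative 1 | tert-butyl (E)-3-methoxypent-2-en-4-ynoate | CC(C)(C)OC(=O)/C=C(OC)\C#C
A4 | alternative 2 | methyl 5-{(1R)-3-(tert-butyldimethylsilyloxy)-1-[4-(triisopropylsilyloxy)phenyl]propyl}-2,4-dihydroxy-6-methylbenzoate | COC(=O)c1c(O)cc(O)c(c1C)[C@@H](c1ccc(O[Si](C(C)C)(C(C)C)C(C)C)cc1)CCO[Si](C)(C)C(C)(C)C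
A5 | alternative 2 | (5S)-7-(tert-butyldimethylsilyloxy)-1-methoxy-5-[4-(triisopropylsilyloxy)phenyl]-1,3-bis(trimethylsilyloxy)hepta-1,3-diene (enol ether geometry not specified) | COC(O[Si](C)(C)C)=CC(O[Si](C)(C)C)=C[C@@H](c1ccc(O[Si](C(C)C)(C(C)C)C(C)C)cc1)CCO[Si](C)(C)C(C)(C)C
A6 | alternative 2 | methyl but-2-ynoate | CC#CC(=O)OC
A7 | alternative 3 | (4R)-7-benzyloxy-4-(4-benzyloxyphenyl)-6-(4-hydroxy-2-oxo-2H-pyran-6-yl)-5-methylchroman-2-one | O=c1cc(O)cc(-c2c(OCc3ccccc3)cc3c(c2C)[C@@H](c2ccc(OCc4ccccc4)cc2)CC(=O)O3)o1
A8 | alternative 3 | (4R)-7-benzyloxy-4-(4-benzyloxyphenyl)-5-methyl-2-oxochroman-6-carbonyl chloride | O=C(Cl)c1c(OCc2ccccc2)cc2c(c1C)[C@@H](c1ccc(OCc3ccccc3)cc1)CC(=O)O2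
A9 | alternative 3 | 1-methoxy-1,3-bis(trimethylsilyloxy)buta-1,3-diene | COC(O[Si](C)(C)C)=CC(=C)O[Si](C)(C)C
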